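## Structural features

Numbering runs from the carboxyl carbon: C1 (CO2H), C2 (CH2), then C3, C4 and C5 (the three carbons of the 1,2-dioxolane, whose two oxygens join C3 to C5), C6 (CH2), C7 (CH bearing a methyl), C8–C11 (four CH2), C12=C13 (E), C14–C15, C16=C17 (E) and a phenyl ring on C17; the configuration is (3R,5R,7R). C3 and C5 are both fully substituted, peroxide-bearing carbons, each with a methyl group, and the two methyls are cis on the five-membered ring; C7 lies 1,3 to C5 across the C6 methylene with no functional group near it. The O–O bond is the fragile element: it excludes catalytic hydrogenation, dissolving metals, LiAlH4, low-valent metals and reactive organometallics, and with them most standard ways of joining or saturating carbon chains. The C1 carboxyl is β to the C3 peroxide oxygen, so an enolisable C1 carbonyl can open the ring by β-elimination under base, and the 1,5-diene with its styrene end rules out late electrophilic or radical reagents. The real difficulty is to create two quaternary C–O stereocentres in a fixed cis relation on a flexible ring and then to relay absolute configuration to the remote C7. The plan exploits the fact that C1–C6 together with the two ring methyls are the eight carbons of m-xylene. With C3 and C5 held 1,3 in a six-membered carbocycle, a peroxide bridge between them can only close cis, and cutting the single missing bond C1–C6 afterwards releases the C1–C2 arm on C3 and the C6 arm on C5.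

## Logic of the disconnections

**34 to 32 and 31.** No C–C bond is cut; the C1 carboxyl is retraced through 33 to 32 and on to its protected form 31. A carbonyl at C1 is β to the C3 peroxide oxygen and would not survive the amide and ylide bases needed for the chain. The gain is a base-stable substrate for every earlier step. The demand is a final oxidation that spares two alkenes and the O–O bond.

**31 to 24 and 29.** The C12=C13 alkene is cut. It is flanked by plain CH2 groups, a one-step E-selective olefination exists for it, and the cut divides the chain into 24, which carries the ring, and 29, which carries the phenyl group, so the styrene arrives ready-made. The forward step must give E geometry under conditions that do not reduce O–O.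

**29 to 25.** The C14–C15 bond and the S–C13 bond are cut: 29 comes through 28, 27 and 26 from 25 and a two-carbon acetate unit. The E-styrene is thereby bought. The demand is alkylation at the CH2Cl terminus without allylic transposition.

**24 to 18 and 20.** The C8–C9 bond is cut, as the alkene of 22, which is saturated to 23 and then oxidised. Organometallic sp3–sp3 coupling is excluded by the peroxide, so the bond is made as an alkene and reduced with diimide while it is the only alkene in the molecule. C9–C12 come from 20, made from 19. The demand is that 18, which is α-branched, does not epimerise at C7.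

**18 to 16 and 14.** The C7–CH3 bond is cut (17 lies between). Methylation of an imide enolate sets C7 under control of a purchased auxiliary. Because the ring is racemic up to here, the same auxiliary turns the two enantiomeric ring series into a pair of diastereomers, of which only 16 is carried on. The demands are high facial selectivity and a chromatographic difference between 16 and its partner from the mirror-image ring.

**14 to 10 and 12.** The C6–C7 bond is cut, as the alkene of 13, again reduced with diimide. 12, made from 11, brings C7, C8 and the auxiliary in one reagent. The demand is an olefination mild enough for an α-peroxy aldehyde with a quaternary α-carbon.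

**10 to 6.** Here a bond is added in the backward sense: C1 and C6, the ends of the two arms in 10, 9 and 8, are rejoined as the alkene of 6. This is the simplifying move, because the acyclic 1,3-stereo problem becomes a bridged bicycle in which the cis relation of the methyls is a geometric necessity. Forward, it demands an alkene cleavage that leaves O–O intact (ozone, then borohydride, through 7) and a way to tell the two primary alcohols of 8 apart (sterics).

**6 to 4, through 5.** The O–C5 bond is cut after iodine is put back on C6. 4 is monocyclic with one stereocentre. The forward step must be a Markovnikov, anti, transannular closure that the hydroperoxide survives.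

**4 to 1.** The O–C3 bond and two C–H bonds are cut: 4 from 3 by desilylation, 3 from 2 by hydroperoxysilylation, 2 from 1 by dearomatisation. All eight carbons of 1 end up in the target. The two faces of each alkene of 2 are enantiotopic and no reliable enantioselective version of this oxidation exists, so the series is racemic until step 12.

## Other disconnections considered

Alternative 1: The cut is C2–C3, with the two acetic acid carbons delivered from an ester tethered to the C6 oxygen. Forward, the acetate A2 would be converted to its silyl ketene acetal, the C3 methyl ketal ionised with Me3SiOTf or TiCl4, and the tethered nucleophile would close the seven-membered lactone A1.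

- In its favour: the bridged lactone can only form on the cis face, which is the equal of the chosen plan on relative configuration.
- Better than the chosen plan: C1 arrives at the carboxyl oxidation level with C6 already differentiated as an alcohol, and the C5 centre could be bought as (R)-2-methylglycidol A3, so no resolution is needed. The (R) assignment assumes that its quaternary carbon becomes C5 either with retention (oxirane CH2 becoming C4) or with inversion by perhydrolysis (oxirane CH2 becoming C6); both mappings call for the same enantiomer.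
- Against it: the C–C bond is formed through a seven-membered transition state onto a peroxide-stabilised cation, where intermolecular reaction and fragmentation of the cation compete. A silyl ketene acetal must be generated in the presence of a peroxy ketal. The stereospecific translation of the carbinol carbon of A3 into a C–OO centre is itself several uncertain steps.
- Comparison: A1 is a β-peroxy lactone and would have to be reduced to diol 8 before the base-mediated chain steps, so most of the oxidation-level advantage would be lost. On step count the two plans are expected to be close. The chosen plan has the more secure ring-forming mechanism; Alternative 1 has the better stereochemical economy.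

Alternative 2: The cuts are C3–C4 and O–C5, with C1 and C6 joined temporarily through an ether oxygen. Forward, SnCl4 would ionise the silylperoxy ketal A5; the tethered methallyl group would attack through its CH2 terminus (closing an oxepane) and the resulting tertiary cation would be captured by the peroxide oxygen, giving the bridged ether A4.

- Better than the chosen plan: both ring bonds of the dioxolane form in one step, and ozone and iodine are avoided.
- Equal: the tether enforces the cis relation; A5 should be reachable in about as many steps as 4; A4 is racemic, as 5 is.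
- Against it: the first bond forms in a seven-membered endo mode with thin precedent for the intramolecular case. More seriously, the tether in A4 is a dialkyl ether between two primary carbons, and no mild method cleaves or regioselectively oxidises such an ether in the presence of O–O. An oxidation of the C1 methylene to lactone A1 is conceivable but unproven on such a substrate.
- Comparison: the chosen plan opens its temporary ring by ozonolysis of an alkene, a far easier release than ether cleavage, and this decides the comparison despite the better bond economy of Alternative 2.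

Alternative 3: The cuts are C4–C5 and O–C3, in an intermolecular annulation. Forward, SnCl4 would ionise the silylperoxy ketal A7, made from (R)-citronellal A8, and the 1,1-disubstituted alkene A9 would add through its CH2 terminus and be closed by the peroxide oxygen to give dioxolane A6.

- Better than the chosen plan: it is the most convergent of the four; the whole C1–C12 skeleton with both arms differentiated appears in one step, and C7 comes from the chiral pool with no auxiliary.
- Equal or better: the intermolecular annulation of such cations with 1,1-disubstituted alkenes is an established reaction type.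
- Against it: nothing connects C3 and C5 while the bonds form, so the cis/trans ratio is expected to be modest and C7 is too remote to bias either new centre. Up to four diastereomers would arise, differing at centres far apart, and only A6 is wanted.
- Comparison: both plans lose material. The chosen plan loses half as the wrong enantiomer but fixes cis by geometry and separates diastereomers with adjacent 1,3-centres. Alternative 3 loses material earlier and more cheaply, but its separation problem is harder and its outcome is not controlled by any structural element.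

Key step: step 4

## Remarks before the steps

- **Assumption on drawing.** Compounds 3–10 are racemic and 13 and 14 are 1:1 mixtures of two diastereomers; each is drawn, named and numbered only as the isomer that leads to the target. In step 12 the undrawn diastereomer of 14 gives the (2S)-methyl imide of the mirror-image (3S,5R) ring, which is removed by chromatography there, so the series is single-isomer from 16 on.
- **Configuration.** The target is (3R,5R,7R). The matching hydroperoxide is (S)-4 and the matching iodide is (1S,2S,5S)-5, with iodine anti to the O–O bridge. Ring descriptors change along the route (for example (3S,5S) in 8–10) only because substituent priorities change; no centre is inverted.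
- **Precursor design.** The hydroperoxide 4 is never stored. The silyl peroxide 3 is the handled form, and 4 is released from it immediately before cyclisation and used as a dilute solution. Silane is the limiting reagent in step 2 to hold the reaction at mono-addition. The volatile alkene 6 is likewise carried in solution. Work with 4–7 is done dilute, cold and behind a shield.

## Steps

Step 1
Reactants: 1 m-xylene
Product: 2 1,5-dimethylcyclohexa-1,4-diene
Conditions: Li, NH3 (l), EtOH, Et2O, −78 → −33 °C
Reagents that add atoms: none
Why: Birch reduction; the two methyl groups direct protonation to the ring carbons between and opposite them, so both methyl-bearing carbons stay vinylic and the unconjugated 1,4-diene is the kinetic product.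

Step 2
Reactants: 2 1,5-dimethylcyclohexa-1,4-diene
Product: 3 triethyl{[(1S)-1,3-dimethylcyclohex-3-en-1-yl]peroxy}silane (racemic)
Conditions: Co(acac)2 (5 mol %), Et3SiH (0.9 equiv), O2 (1 atm), ClCH2CH2Cl, rt
Reagents that add atoms: dioxygen O=O; triethylsilane CC[SiH](CC)CC
Why: Mukaiyama–Isayama hydroperoxysilylation; a cobalt hydride transfers a hydrogen atom to the CH end of one trisubstituted alkene, the tertiary radical captures O2 and the peroxyl is silylated, giving the Markovnikov tertiary silyl peroxide. The two faces of each alkene of 2 are enantiotopic, so 3 is racemic, and limiting silane keeps the second alkene intact.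

Step 3
Reactants: 3 triethyl{[(1S)-1,3-dimethylcyclohex-3-en-1-yl]peroxy}silane
Product: 4 (1S)-1,3-dimethylcyclohex-3-en-1-yl hydroperoxide (racemic)
Conditions: HCl (cat.), MeOH, 0 °C; NaHCO3; exchange into CH2Cl2, solution used at once
Reagents that add atoms: none
Why: Acid-catalysed methanolysis of the O–Si bond of a silyl peroxide; no bond to the tertiary carbon is touched, and the hydroperoxide is kept in dilute solution for safety.

Step 4
Reactants: 4 (1S)-1,3-dimethylcyclohex-3-en-1-yl hydroperoxide
Product: 5 (1S,2S,5S)-2-iodo-1,5-dimethyl-6,7-dioxabicyclo[3.2.1]octane (racemic)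
Conditions: N-iodosuccinimide (1.2 equiv), CH2Cl2, 0 °C → rt, dark
Reagents that add atoms: N-iodosuccinimide O=C1CCC(=O)N1I
Why: N-Iodosuccinimide transfers electrophilic iodine reversibly to either face of the trisubstituted ring alkene of 4; only the iodonium ion on the face opposite the hydroperoxide can be opened, and it is opened at its methyl-bearing carbon by the terminal oxygen of the axial OOH group held 1,3 across the ring, the proton going to succinimide anion. The closest known reaction type is the halocyclisation of unsaturated hydroperoxides to 1,2-dioxolanes, here in the transannular mode familiar from iodolactonisation of cyclohex-3-ene-1-carboxylic acid. One ring is closed, the 1,2-dioxolane, by 5-exo attack on the iodonium ion, which gives the 6,7-dioxabicyclo[3.2.1]octane. The new quaternary centre (C1 of 5, C5 of the target) is controlled by the tether: a two-oxygen bridge across a six-membered ring can only be diaxial, so the two methyl groups must be cis on the dioxolane. The CHI centre (C2 of 5) is controlled by anti opening of the iodonium ion, which places iodine axial and anti to the new C–O bond, as the next step requires. Regioselectivity is needed, since attack at the CH carbon would give a 2,3-dioxabicyclo[2.2.2]octane; it is secured by the Markovnikov polarisation of the iodonium ion and by the chair-like geometry of the 1,3-diaxial closure as against the boat required for the other. Chemoselectivity for the alkene over oxidation of the OOH group is helped by iodide-free conditions at 0 °C in the dark.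

Step 5
Reactants: 5 (1S,2S,5S)-2-iodo-1,5-dimethyl-6,7-dioxabicyclo[3.2.1]octane
Product: 6 (1S,5S)-1,5-dimethyl-6,7-dioxabicyclo[3.2.1]oct-2-ene (racemic)
Conditions: DBU, THF, 60 °C; product kept as a CH2Cl2 solution
Reagents that add atoms: none
Why: E2 elimination; the axial iodide has one anti-periplanar hydrogen, on C3, and the other neighbour is quaternary, so a single alkene can form. Neither peroxide carbon carries hydrogen, so base-induced Kornblum–DeLaMare cleavage is impossible.

Step 6
Reactants: 6 (1S,5S)-1,5-dimethyl-6,7-dioxabicyclo[3.2.1]oct-2-ene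
Product: 8 2-[(3S,5S)-5-(hydroxymethyl)-3,5-dimethyl-1,2-dioxolan-3-yl]ethan-1-ol (racemic), via secondary ozonide 7 (not isolated)
Conditions: O3, CH2Cl2, −78 °C; then NaBH4, MeOH, −78 → 0 °C
Reagents that add atoms: ozone [O-][O+]=O
Why: Ozonolysis (Criegee mechanism) with borohydride reduction of the ozonide; a di-tertiary dialkyl peroxide is inert to ozone and to NaBH4 at low temperature, and the reductive work-up means the base-sensitive β-peroxy aldehyde never accumulates. No stereocentre is touched.

Step 7
Reactants: 8 2-[(3S,5S)-5-(hydroxymethyl)-3,5-dimethyl-1,2-dioxolan-3-yl]ethan-1-ol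
Product: 9 [(3S,5S)-5-(2-{[tert-butyl(diphenyl)silyl]oxy}ethyl)-3,5-dimethyl-1,2-dioxolan-3-yl]methanol (racemic)
Conditions: t-BuPh2SiCl (1.0 equiv), imidazole, CH2Cl2, −20 → 0 °C
Reagents that add atoms: tert-butyl(chloro)diphenylsilane CC(C)(C)[Si](Cl)(c1ccccc1)c1ccccc1
Why: Sterically selective silylation; the bulky chlorosilane should react much faster at the unhindered CH2CH2OH than at the neopentyl-type CH2OH on the quaternary ring carbon.

Step 8
Reactants: 9 [(3S,5S)-5-(2-{[tert-butyl(diphenyl)silyl]oxy}ethyl)-3,5-dimethyl-1,2-dioxolan-3-yl]methanol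
Product: 10 (3S,5S)-5-(2-{[tert-butyl(diphenyl)silyl]oxy}ethyl)-3,5-dimethyl-1,2-dioxolane-3-carbaldehyde (racemic)
Conditions: Dess–Martin periodinane, NaHCO3, CH2Cl2, 0 °C → rt
Reagents that add atoms: none
Why: Dess–Martin oxidation; the aldehyde has a quaternary α-carbon and cannot enolise, and the reagent does not affect O–O or the silyl ether.

Step 9
Reactants: 11 (4S)-4-benzyl-1,3-oxazolidin-2-one
Product: 12 diethyl {2-[(4S)-4-benzyl-2-oxo-1,3-oxazolidin-3-yl]-2-oxoethyl}phosphonate
Conditions: (EtO)2P(O)CH2CO2H, t-BuCOCl, Et3N, THF, −20 °C; then 11, LiCl, → rt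
Reagents that add atoms: (diethoxyphosphoryl)acetic acid CCOP(=O)(OCC)CC(=O)O
Why: N-Acylation of an oxazolidinone by a pivaloyl mixed anhydride with LiCl and Et3N activation; the bulky pivaloyl carbonyl is not attacked.

Step 10
Reactants: 10 (3S,5S)-5-(2-{[tert-butyl(diphenyl)silyl]oxy}ethyl)-3,5-dimethyl-1,2-dioxolane-3-carbaldehyde; 12 diethyl {2-[(4S)-4-benzyl-2-oxo-1,3-oxazolidin-3-yl]-2-oxoethyl}phosphonate
Product: 13 (4S)-4-benzyl-3-{(2E)-3-[(3S,5S)-5-(2-{[tert-butyl(diphenyl)silyl]oxy}ethyl)-3,5-dimethyl-1,2-dioxolan-3-yl]prop-2-enoyl}-1,3-oxazolidin-2-one (1:1 with its diastereomer from the mirror-image ring)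
Conditions: LiCl, i-Pr2NEt, MeCN, rt
Reagents that add atoms: none
Why: Horner–Wadsworth–Emmons olefination under Masamune–Roush conditions; the amine base is mild enough for the α-peroxy aldehyde, and the stabilised phosphonate gives the E enoyl imide. Both enantiomers of 10 react alike.

Step 11
Reactants: 13 (4S)-4-benzyl-3-{(2E)-3-[(3S,5S)-5-(2-{[tert-butyl(diphenyl)silyl]oxy}ethyl)-3,5-dimethyl-1,2-dioxolan-3-yl]prop-2-enoyl}-1,3-oxazolidin-2-one
Product: 14 (4S)-4-benzyl-3-{3-[(3R,5S)-5-(2-{[tert-butyl(diphenyl)silyl]oxy}ethyl)-3,5-dimethyl-1,2-dioxolan-3-yl]propanoyl}-1,3-oxazolidin-2-one (1:1 with its diastereomer from the mirror-image ring)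
Conditions: KO2CN=NCO2K, AcOH, MeOH/CH2Cl2, 0 °C → rt
Reagents that add atoms: none
Why: Diimide reduction; concerted syn transfer of two hydrogens saturates the C6=C7 alkene without cleaving O–O, which catalytic hydrogenation would not spare.

Step 12
Reactants: 14 (4S)-4-benzyl-3-{3-[(3R,5S)-5-(2-{[tert-butyl(diphenyl)silyl]oxy}ethyl)-3,5-dimethyl-1,2-dioxolan-3-yl]propanoyl}-1,3-oxazolidin-2-one
Product: 16 (4S)-4-benzyl-3-{(2S)-3-[(3R,5S)-5-(2-{[tert-butyl(diphenyl)silyl]oxy}ethyl)-3,5-dimethyl-1,2-dioxolan-3-yl]-2-methylpropanoyl}-1,3-oxazolidin-2-one, via sodium enolate 15 (not isolated)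
Conditions: NaN(SiMe3)2, THF, −78 °C; MeI, −78 → −40 °C; chromatography
Reagents that add atoms: iodomethane CI
Why: Evans asymmetric alkylation; the chelated Z sodium enolate is shielded on one face by the benzyl group and iodomethane enters from the other, giving the (2S) imide, which is C7 (R) of the target. The auxiliary sets (2S) in both ring series, so the material from the mirror-image ring is a diastereomer of 16 that differs in the 1,3-relation of C5 and C7, and it is removed here by chromatography.

Step 13
Reactants: 16 (4S)-4-benzyl-3-{(2S)-3-[(3R,5S)-5-(2-{[tert-butyl(diphenyl)silyl]oxy}ethyl)-3,5-dimethyl-1,2-dioxolan-3-yl]-2-methylpropanoyl}-1,3-oxazolidin-2-one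
Product: 17 (2S)-3-[(3R,5S)-5-(2-{[tert-butyl(diphenyl)silyl]oxy}ethyl)-3,5-dimethyl-1,2-dioxolan-3-yl]-2-methylpropan-1-ol
Conditions: LiBH4, MeOH (1 equiv), Et2O, 0 °C
Reagents that add atoms: none
Why: Reductive removal of the auxiliary by borohydride attack at the exocyclic imide carbonyl; a hindered di-tertiary peroxide and the silyl ether are expected to tolerate LiBH4 at 0 °C, and C7 is not epimerised.

Step 14
Reactants: 17 (2S)-3-[(3R,5S)-5-(2-{[tert-butyl(diphenyl)silyl]oxy}ethyl)-3,5-dimethyl-1,2-dioxolan-3-yl]-2-methylpropan-1-ol
Product: 18 (2S)-3-[(3R,5S)-5-(2-{[tert-butyl(diphenyl)silyl]oxy}ethyl)-3,5-dimethyl-1,2-dioxolan-3-yl]-2-methylpropanal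
Conditions: Dess–Martin periodinane, NaHCO3, CH2Cl2, 0 °C; used at once
Reagents that add atoms: none
Why: Buffered Dess–Martin oxidation, chosen because it is non-basic and should not epimerise the α-methyl aldehyde; immediate use guards C7 further.

Step 15
Reactants: 19 4-bromobutan-1-ol
Product: 20 (4-hydroxybutyl)triphenylphosphonium bromide
Conditions: PPh3, MeCN, reflux
Reagents that add atoms: triphenylphosphine c1ccc(cc1)P(c1ccccc1)c1ccccc1
Why: SN2 quaternisation of triphenylphosphine by a primary bromide; the salt crystallises and needs no chromatography.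

Step 16
Reactants: 18 (2S)-3-[(3R,5S)-5-(2-{[tert-butyl(diphenyl)silyl]oxy}ethyl)-3,5-dimethyl-1,2-dioxolan-3-yl]-2-methylpropanal; 20 (4-hydroxybutyl)triphenylphosphonium bromide
Product: 22 (4Z,6S)-7-[(3R,5S)-5-(2-{[tert-butyl(diphenyl)silyl]oxy}ethyl)-3,5-dimethyl-1,2-dioxolan-3-yl]-6-methylhept-4-en-1-ol, via alkoxide ylide 21 (not isolated)
Conditions: 20 (2 equiv), NaN(SiMe3)2 (4 equiv), THF, 0 °C; then 18, −78 °C → rt
Reagents that add atoms: none
Why: Wittig olefination with a non-stabilised ylide carried as its alkoxide; at −78 °C addition to the aldehyde should outrun enolisation, so C7 is kept. The Z geometry expected is irrelevant because the alkene is saturated next.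

Step 17
Reactants: 22 (4Z,6S)-7-[(3R,5S)-5-(2-{[tert-butyl(diphenyl)silyl]oxy}ethyl)-3,5-dimethyl-1,2-dioxolan-3-yl]-6-methylhept-4-en-1-ol
Product: 23 (6R)-7-[(3R,5S)-5-(2-{[tert-butyl(diphenyl)silyl]oxy}ethyl)-3,5-dimethyl-1,2-dioxolan-3-yl]-6-methylheptan-1-ol
Conditions: KO2CN=NCO2K, AcOH, MeOH/CH2Cl2, rt
Reagents that add atoms: none
Why: Diimide reduction of the only alkene present, placed before the C12=C13 and C16=C17 alkenes exist; O–O is untouched. The descriptor at C7 changes to R through priorities only.

Step 18
Reactants: 23 (6R)-7-[(3R,5S)-5-(2-{[tert-butyl(diphenyl)silyl]oxy}ethyl)-3,5-dimethyl-1,2-dioxolan-3-yl]-6-methylheptan-1-ol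
Product: 24 (6R)-7-[(3R,5S)-5-(2-{[tert-butyl(diphenyl)silyl]oxy}ethyl)-3,5-dimethyl-1,2-dioxolan-3-yl]-6-methylheptanal
Conditions: Dess–Martin periodinane, NaHCO3, CH2Cl2, rt
Reagents that add atoms: none
Why: Dess–Martin oxidation of an unhindered primary alcohol to the aldehyde with no over-oxidation and no effect on O–O.

Step 19
Reactants: 25 trans-cinnamyl chloride
Product: 26 tert-butyl (4E)-5-phenylpent-4-enoate
Conditions: t-BuOAc, LiN(i-Pr)2, THF, −78 °C; then 25, DMPU, −78 → 0 °C
Reagents that add atoms: tert-butyl acetate CC(=O)OC(C)(C)C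
Why: SN2 alkylation of a lithium ester enolate by a primary allylic chloride at its CH2Cl terminus; the tert-butyl ester resists self-condensation and the E alkene is carried through unchanged.

Step 20
Reactants: 26 tert-butyl (4E)-5-phenylpent-4-enoate
Product: 27 (4E)-5-phenylpent-4-en-1-ol
Conditions: LiAlH4, THF, 0 °C
Reagents that add atoms: none
Why: Hydride reduction of the ester to the primary alcohol; the styrene alkene is not conjugated to the carbonyl and is not reduced.

Step 21
Reactants: 27 (4E)-5-phenylpent-4-en-1-ol
Product: 28 1-phenyl-5-{[(4E)-5-phenylpent-4-en-1-yl]sulfanyl}-1H-tetrazole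
Conditions: 1-phenyl-1H-tetrazole-5-thiol, PPh3, i-PrO2CN=NCO2i-Pr, THF, 0 °C → rt
Reagents that add atoms: 1-phenyl-1H-tetrazole-5-thiol Sc1nnnn1-c1ccccc1
Why: Mitsunobu thioetherification of a primary alcohol with an acidic heteroaryl thiol.

Step 22
Reactants: 28 1-phenyl-5-{[(4E)-5-phenylpent-4-en-1-yl]sulfanyl}-1H-tetrazole
Product: 29 1-phenyl-5-{[(4E)-5-phenylpent-4-en-1-yl]sulfonyl}-1H-tetrazole
Conditions: (NH4)6Mo7O24·4H2O (10 mol %), H2O2 (30 % aq.), EtOH, 0 °C → rt
Reagents that add atoms: hydrogen peroxide OO
Why: Molybdate-catalysed oxidation of sulfide to sulfone; the peroxomolybdate oxidises sulfur far faster than it epoxidises the styrene alkene.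

Step 23
Reactants: 24 (6R)-7-[(3R,5S)-5-(2-{[tert-butyl(diphenyl)silyl]oxy}ethyl)-3,5-dimethyl-1,2-dioxolan-3-yl]-6-methylheptanal; 29 1-phenyl-5-{[(4E)-5-phenylpent-4-en-1-yl]sulfonyl}-1H-tetrazole
Product: 31 tert-butyl(2-{(3S,5R)-3,5-dimethyl-5-[(2R,7E,11E)-2-methyl-12-phenyldodeca-7,11-dien-1-yl]-1,2-dioxolan-3-yl}ethoxy)diphenylsilane, via potassium sulfonyl carbanion 30 (not isolated)
Conditions: 29, KN(SiMe3)2, DME, −60 °C; then 24, −60 °C → rt
Reagents that add atoms: none
Why: Julia–Kocienski olefination; the sulfonyl carbanion adds to the aldehyde, Smiles rearrangement follows, and SO2 and the tetrazolone are lost. A potassium counter-ion in DME favours the anti adduct and hence the E C12=C13 alkene; no stereocentre is involved, and the peroxide and silyl ether should tolerate the amide base at low temperature.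

Step 24
Reactants: 31 tert-butyl(2-{(3S,5R)-3,5-dimethyl-5-[(2R,7E,11E)-2-methyl-12-phenyldodeca-7,11-dien-1-yl]-1,2-dioxolan-3-yl}ethoxy)diphenylsilane
Product: 32 2-{(3S,5R)-3,5-dimethyl-5-[(2R,7E,11E)-2-methyl-12-phenyldodeca-7,11-dien-1-yl]-1,2-dioxolan-3-yl}ethan-1-ol
Conditions: Bu4NF, AcOH, THF, 0 °C → rt
Reagents that add atoms: none
Why: Fluoride cleavage of the Si–O bond; the acetic acid buffer keeps the medium near neutral.

Step 25
Reactants: 32 2-{(3S,5R)-3,5-dimethyl-5-[(2R,7E,11E)-2-methyl-12-phenyldodeca-7,11-dien-1-yl]-1,2-dioxolan-3-yl}ethan-1-ol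
Product: 34 2-{(3R,5R)-3,5-dimethyl-5-[(2R,7E,11E)-2-methyl-12-phenyldodeca-7,11-dien-1-yl]-1,2-dioxolan-3-yl}acetic acid, via aldehyde 33 (not isolated)
Conditions: TEMPO (20 mol %), PhI(OAc)2 (2.2 equiv), MeCN/H2O (1:1), rt
Reagents that add atoms: water O
Why: Oxoammonium-mediated oxidation; the alcohol goes to aldehyde 33, whose hydrate is oxidised on to the acid in the aqueous medium. The near-neutral conditions should not trigger β-elimination of the peroxide, and both alkenes are inert to the reagent.

## Compound list

1 | m-xylene (1,3-dimethylbenzene) | Cc1cccc(C)c1 | starting material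
2 | 1,5-dimethylcyclohexa-1,4-diene | CC1=CCC=C(C)C1 | intermediate
3 | triethyl{[(1S)-1,3-dimethylcyclohex-3-en-1-yl]peroxy}silane (racemic) | C1C=C(C)C[C@](C)(C1)OO[Si](CC)(CC)CC | intermediate
4 | (1S)-1,3-dimethylcyclohex-3-en-1-yl hydroperoxide (racemic) | C1C=C(C)C[C@](C)(C1)OO | intermediate
5 | (1S,2S,5S)-2-iodo-1,5-dimethyl-6,7-dioxabicyclo[3.2.1]octane, iodine anti to the O–O bridge (racemic) | C1[C@H](I)[C@]2(C)C[C@](C)(C1)OO2 | intermediate
6 | (1S,5S)-1,5-dimethyl-6,7-dioxabicyclo[3.2.1]oct-2-ene (racemic) | C1=C[C@]2(C)C[C@](C)(C1)OO2 | intermediate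
7 | secondary ozonide of 6 (1,2,4-trioxolane across the former C2=C3 alkene; configuration at the two acetal carbons not defined) | C1C2OC(OO2)[C@]3(C)C[C@@]1(C)OO3 | intermediate (not isolated)
8 | 2-[(3S,5S)-5-(hydroxymethyl)-3,5-dimethyl-1,2-dioxolan-3-yl]ethan-1-ol (racemic) | OC[C@]1(C)C[C@](C)(CCO)OO1 | intermediate
9 | [(3S,5S)-5-(2-{[tert-butyl(diphenyl)silyl]oxy}ethyl)-3,5-dimethyl-1,2-dioxolan-3-yl]methanol (racemic) | OC[C@]1(C)C[C@](C)(CCO[Si](c2ccccc2)(c2ccccc2)C(C)(C)C)OO1 | intermediate
10 | (3S,5S)-5-(2-{[tert-butyl(diphenyl)silyl]oxy}ethyl)-3,5-dimethyl-1,2-dioxolane-3-carbaldehyde (racemic) | O=C[C@]1(C)C[C@](C)(CCO[Si](c2ccccc2)(c2ccccc2)C(C)(C)C)OO1 | intermediate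
11 | (4S)-4-benzyl-1,3-oxazolidin-2-one | O=C1OC[C@H](Cc2ccccc2)N1 | starting material
12 | diethyl {2-[(4S)-4-benzyl-2-oxo-1,3-oxazolidin-3-yl]-2-oxoethyl}phosphonate | CCOP(=O)(OCC)CC(=O)N1[C@@H](Cc2ccccc2)COC1=O | intermediate
13 | (4S)-4-benzyl-3-{(2E)-3-[(3S,5S)-5-(2-{[tert-butyl(diphenyl)silyl]oxy}ethyl)-3,5-dimethyl-1,2-dioxolan-3-yl]prop-2-enoyl}-1,3-oxazolidin-2-one (1:1 with the mirror-ring diastereomer) | O=C(/C=C/[C@]1(C)C[C@](C)(CCO[Si](c2ccccc2)(c2ccccc2)C(C)(C)C)OO1)N1[C@@H](Cc2ccccc2)COC1=O | intermediate
14 | (4S)-4-benzyl-3-{3-[(3R,5S)-5-(2-{[tert-butyl(diphenyl)silyl]oxy}ethyl)-3,5-dimethyl-1,2-dioxolan-3-yl]propanoyl}-1,3-oxazolidin-2-one (1:1 with the mirror-ring diastereomer) | O=C(CC[C@]1(C)C[C@](C)(CCO[Si](c2ccccc2)(c2ccccc2)C(C)(C)C)OO1)N1[C@@H](Cc2ccccc2)COC1=O | intermediate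
15 | sodium (Z)-enolate of 14 | [Na+].[O-]/C(=C\C[C@]1(C)C[C@](C)(CCO[Si](c2ccccc2)(c2ccccc2)C(C)(C)C)OO1)N1[C@@H](Cc2ccccc2)COC1=O | intermediate (not isolated)
16 | (4S)-4-benzyl-3-{(2S)-3-[(3R,5S)-5-(2-{[tert-butyl(diphenyl)silyl]oxy}ethyl)-3,5-dimethyl-1,2-dioxolan-3-yl]-2-methylpropanoyl}-1,3-oxazolidin-2-one | O=C([C@@H](C)C[C@]1(C)C[C@](C)(CCO[Si](c2ccccc2)(c2ccccc2)C(C)(C)C)OO1)N1[C@@H](Cc2ccccc2)COC1=O | intermediate
17 | (2S)-3-[(3R,5S)-5-(2-{[tert-butyl(diphenyl)silyl]oxy}ethyl)-3,5-dimethyl-1,2-dioxolan-3-yl]-2-methylpropan-1-ol | OC[C@@H](C)C[C@]1(C)C[C@](C)(CCO[Si](c2ccccc2)(c2ccccc2)C(C)(C)C)OO1 | intermediate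
18 | (2S)-3-[(3R,5S)-5-(2-{[tert-butyl(diphenyl)silyl]oxy}ethyl)-3,5-dimethyl-1,2-dioxolan-3-yl]-2-methylpropanal | O=C[C@@H](C)C[C@]1(C)C[C@](C)(CCO[Si](c2ccccc2)(c2ccccc2)C(C)(C)C)OO1 | intermediate
19 | 4-bromobutan-1-ol | OCCCCBr | starting material
20 | (4-hydroxybutyl)triphenylphosphonium bromide | [Br-].OCCCC[P+](c1ccccc1)(c1ccccc1)c1ccccc1 | intermediate
21 | sodium 4-(triphenyl-λ5-phosphanylidene)butan-1-olate | [Na+].[O-]CCCC=P(c1ccccc1)(c1ccccc1)c1ccccc1 | intermediate (not isolated)
22 | (4Z,6S)-7-[(3R,5S)-5-(2-{[tert-butyl(diphenyl)silyl]oxy}ethyl)-3,5-dimethyl-1,2-dioxolan-3-yl]-6-methylhept-4-en-1-ol | OCCC/C=C\[C@@H](C)C[C@]1(C)C[C@](C)(CCO[Si](c2ccccc2)(c2ccccc2)C(C)(C)C)OO1 | intermediate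
23 | (6R)-7-[(3R,5S)-5-(2-{[tert-butyl(diphenyl)silyl]oxy}ethyl)-3,5-dimethyl-1,2-dioxolan-3-yl]-6-methylheptan-1-ol | OCCCCC[C@@H](C)C[C@]1(C)C[C@](C)(CCO[Si](c2ccccc2)(c2ccccc2)C(C)(C)C)OO1 | intermediate
24 | (6R)-7-[(3R,5S)-5-(2-{[tert-butyl(diphenyl)silyl]oxy}ethyl)-3,5-dimethyl-1,2-dioxolan-3-yl]-6-methylheptanal | O=CCCCC[C@@H](C)C[C@]1(C)C[C@](C)(CCO[Si](c2ccccc2)(c2ccccc2)C(C)(C)C)OO1 | intermediate
25 | trans-cinnamyl chloride, [(1E)-3-chloroprop-1-en-1-yl]benzene | ClC/C=C/c1ccccc1 | starting material
26 | tert-butyl (4E)-5-phenylpent-4-enoate | CC(C)(C)OC(=O)CC/C=C/c1ccccc1 | intermediate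
27 | (4E)-5-phenylpent-4-en-1-ol | OCCC/C=C/c1ccccc1 | intermediate
28 | 1-phenyl-5-{[(4E)-5-phenylpent-4-en-1-yl]sulfanyl}-1H-tetrazole | c1ccccc1-n1nnnc1SCCC/C=C/c1ccccc1 | intermediate
29 | 1-phenyl-5-{[(4E)-5-phenylpent-4-en-1-yl]sulfonyl}-1H-tetrazole | O=S(=O)(CCC/C=C/c1ccccc1)c1nnnn1-c1ccccc1 | intermediate
30 | potassium salt of the α-sulfonyl carbanion of 29 | [K+].[CH-](CC/C=C/c1ccccc1)S(=O)(=O)c1nnnn1-c1ccccc1 | intermediate (not isolated)
31 | tert-butyl(2-{(3S,5R)-3,5-dimethyl-5-[(2R,7E,11E)-2-methyl-12-phenyldodeca-7,11-dien-1-yl]-1,2-dioxolan-3-yl}ethoxy)diphenylsilane | C[C@H](CCCC/C=C/CC/C=C/c1ccccc1)C[C@]1(C)C[C@](C)(CCO[Si](c2ccccc2)(c2ccccc2)C(C)(C)C)OO1 | intermediate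
32 | 2-{(3S,5R)-3,5-dimethyl-5-[(2R,7E,11E)-2-methyl-12-phenyldodeca-7,11-dien-1-yl]-1,2-dioxolan-3-yl}ethan-1-ol | C[C@H](CCCC/C=C/CC/C=C/c1ccccc1)C[C@]1(C)C[C@](C)(CCO)OO1 | intermediate
33 | 2-{(3R,5R)-3,5-dimethyl-5-[(2R,7E,11E)-2-methyl-12-phenyldodeca-7,11-dien-1-yl]-1,2-dioxolan-3-yl}acetaldehyde | C[C@H](CCCC/C=C/CC/C=C/c1ccccc1)C[C@]1(C)C[C@](C)(CC=O)OO1 | intermediate (not isolated)
34 | 2-{(3R,5R)-3,5-dimethyl-5-[(2R,7E,11E)-2-methyl-12-phenyldodeca-7,11-dien-1-yl]-1,2-dioxolan-3-yl}acetic acid (CNP0204107.4) | C[C@H](CCCC/C=C/CC/C=C/c1ccccc1)C[C@]1(C)C[C@](C)(CC(=O)O)OO1 | target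

## Step count and least certain steps

Total: 25 steps. Longest linear sequence: 19 steps, from 1 to 34 (steps 1–8, 10–14, 16–18, 23–25).

**Step 4 (key step).** The most likely failure is redox consumption of the hydroperoxide by the iodinating agent or by iodide formed in the flask, together with reversal of the iodoperoxidation; leakage to closure at the CH carbon is a smaller risk. Fallback, from 4 to 6: cycloperoxymercuration of 4 with Hg(OAc)2 in CH2Cl2, which is reversible and non-oxidising, followed by exchange with KBr, would give bromo[(1S,2S,5S)-1,5-dimethyl-6,7-dioxabicyclo[3.2.1]octan-2-yl]mercury F1. Bromodemercuration with Br2 in pyridine, conditions that favour retention, would give (1S,2S,5S)-2-bromo-1,5-dimethyl-6,7-dioxabicyclo[3.2.1]octane F2, with bromine axial as iodine is in 5. DBU elimination of F2 rejoins the route at 6. The mercury residues make this a small-scale option only.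

**Step 2.** Three processes threaten the mono-adduct: re-aromatisation to 1 by loss of the doubly allylic hydrogens under the radical conditions, addition to both alkenes, and transannular cyclisation of the intermediate peroxyl radical onto the second alkene. Fallback, from 2 to 4: mono-epoxidation of 2 with mCPBA (1 equiv, CH2Cl2, 0 °C) would give 1,3-dimethyl-7-oxabicyclo[4.1.0]hept-3-ene F3. LiAlH4 opens it at the CH carbon to 1,3-dimethylcyclohex-3-en-1-ol F4; no peroxide is present at that stage. Perhydrolysis of the tertiary alcohol (50 % H2O2, cat. H2SO4, 0 °C, behind a shield) then gives racemic 4, where the route is rejoined.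

**Step 12.** The alkylation itself is standard; the risk lies in the resolution, namely insufficient chromatographic discrimination between 16 and its diastereomer from the mirror-image ring, whose differing centres are separated by a methylene. Fallback, from racemic 9 back to 9: the enantiomers of 9 are separated directly by preparative chromatography on a chiral stationary phase, for which the silyl ether supplies a chromophore and aromatic contact points. The (3S,5S) enantiomer re-enters the route at 9, after which 13, 14 and 16 are single isomers and step 12 needs no separation. This fallback makes no new compound (F0).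

**Step 13.** Hydride may attack the O–O bond, or the hindered α-branched imide may be cleaved in the ring instead of at the exocyclic carbonyl. Fallback, from 16 to 17: hydrolysis with LiOH/H2O2 (THF/H2O, 0 °C, Na2SO3 quench), which a dialkyl peroxide tolerates, would give (2S)-3-[(3R,5S)-5-(2-{[tert-butyl(diphenyl)silyl]oxy}ethyl)-3,5-dimethyl-1,2-dioxolan-3-yl]-2-methylpropanoic acid F5. Activation with isobutyl chloroformate and N-methylmorpholine gives the mixed carbonic anhydride F6, which is not isolated and is reduced with NaBH4 in THF/H2O at 0 °C to 17, where the route is rejoined.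

## Further compounds

F1 | step 4 | bromo[(1S,2S,5S)-1,5-dimethyl-6,7-dioxabicyclo[3.2.1]octan-2-yl]mercury (racemic) | C1[C@H]([Hg]Br)[C@]2(C)C[C@](C)(C1)OO2
F2 | step 4 | (1S,2S,5S)-2-bromo-1,5-dimethyl-6,7-dioxabicyclo[3.2.1]octane (racemic) | C1[C@H](Br)[C@]2(C)C[C@](C)(C1)OO2
F3 | step 2 | 1,3-dimethyl-7-oxabicyclo[4.1.0]hept-3-ene (racemic, cis-fused) | CC1=CCC2OC2(C)C1
F4 | step 2 | 1,3-dimethylcyclohex-3-en-1-ol (racemic) | CC1=CCCC(C)(O)C1
F0 | step 12 | none | none
F5 | step 13 | (2S)-3-[(3R,5S)-5-(2-{[tert-butyl(diphenyl)silyl]oxy}ethyl)-3,5-dimethyl-1,2-dioxolan-3-yl]-2-methylpropanoic acid | OC(=O)[C@@H](C)C[C@]1(C)C[C@](C)(CCO[Si](c2ccccc2)(c2ccccc2)C(C)(C)C)OO1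
F6 | step 13 | mixed anhydride of F5 with isobutyl hydrogen carbonate | CC(C)COC(=O)OC(=O)[C@@H](C)C[C@]1(C)C[C@](C)(CCO[Si](c2ccccc2)(c2ccccc2)C(C)(C)C)OO1
A1 | alternative 1 | (1S,6R)-1,6-dimethyl-3,7,8-trioxabicyclo[4.2.1]nonan-4-one | O=C1OC[C@]2(C)C[C@](C)(C1)OO2
A2 | alternative 1 | [(3S)-5-methoxy-3,5-dimethyl-1,2-dioxolan-3-yl]methyl acetate (either epimer at the ketal carbon) | CC(=O)OC[C@]1(C)CC(C)(OC)OO1
A3 | alternative 1 | (R)-2-methylglycidol, [(2R)-2-methyloxiran-2-yl]methanol | OC[C@]1(C)CO1
A4 | alternative 2 | (1S,6S)-1,6-dimethyl-3,7,8-trioxabicyclo[4.2.1]nonane (racemic, needed enantiomer drawn) | C1OC[C@]2(C)C[C@](C)(C1)OO2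
A5 | alternative 2 | triethyl({2-methoxy-4-[(2-methylprop-2-en-1-yl)oxy]butan-2-yl}peroxy)silane (racemic) | C=C(C)COCCC(C)(OC)OO[Si](CC)(CC)CC
A6 | alternative 3 | (6R)-7-[(3R,5S)-5-(2-{[tert-butyl(diphenyl)silyl]oxy}ethyl)-3,5-dimethyl-1,2-dioxolan-3-yl]-6-methylheptyl 2,2-dimethylpropanoate | C[C@H](CCCCCOC(=O)C(C)(C)C)C[C@]1(C)C[C@](C)(CCO[Si](c2ccccc2)(c2ccccc2)C(C)(C)C)OO1
A7 | alternative 3 | (6R)-8-methoxy-6-methyl-8-[(triethylsilyl)peroxy]nonyl 2,2-dimethylpropanoate (either epimer at the ketal carbon) | C[C@H](CCCCCOC(=O)C(C)(C)C)CC(C)(OC)OO[Si](CC)(CC)CC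
A8 | alternative 3 | (R)-citronellal, (3R)-3,7-dimethyloct-6-enal | C[C@H](CCC=C(C)C)CC=O
A9 | alternative 3 | tert-butyl[(3-methylbut-3-en-1-yl)oxy]diphenylsilane | C=C(C)CCO[Si](c1ccccc1)(c1ccccc1)C(C)(C)C
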